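**Retrosynthetic overview**

1. Carbons are labelled C1–C30 in the order of the target SMILES: ring A = C7-C8-C9-C10-C11, ring B = C13-C14-C15-C16-C26, ring C = C9-C10-C11-C13-C14-C15, cyclopropanes = C5/C6/C28 and C17/C18/C23.
2. Feature: C11 is quaternary, carries methyl C12 and lies between the carbonyl-derived C7 and the methylene C10 of ring A, the footprint of a 1,2-shift from a cyclobutanol carbon (C7) to a cation at C11. Ring A is therefore cut at C10–C11 back to a 1-alkenylcyclobutanol (protio-semipinacol ring expansion), which also fixes C11 relative to C13.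
3. Before it: the alkenylcyclobutanol comes from cyclobutanone and a ring-B vinyllithium (Shapiro reaction); ring B comes from 2-methylcyclopent-2-en-1-one by asymmetric conjugate addition of an isopropenyl group (sets C13, then trans C26).
4. After it: C8=C9 desaturation, ring C by C9–C15 Michael closure (the 11S,13S pair allows only the syn tricycle), enol triflates at C7 and C16, then the C6–C7 and C16–C17 bonds by double Negishi coupling with one cis-cyclopropylzinc reagent made from 3,3-dimethylcyclopropene.
5. Ring order: B (from the starting enone), A (step 6), C (step 9); the two cyclopropanes are made separately and attached last, then the side-chain ketals are removed.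

Key step: step 6

Remark: the chiral catalysts of steps 1 and 6 are written with one absolute configuration; their sense of induction is assumed, and the mirror-image catalyst is used where it proves to be the matched one.

**Route**

Step 1
Reactants: 1 2-methylcyclopent-2-en-1-one; 2 2-bromopropene
Product: 6 (2R,3S)-2-methyl-3-(prop-1-en-2-yl)cyclopentan-1-one, via isopropenyllithium 3 (not isolated), via dimethyl(isopropenyl)aluminium 4 (not isolated), via dimethylaluminium enolate 5 (not isolated)
Conditions: 2, t-BuLi (2 equiv), Et2O, −78 °C; Me2AlCl; then 1, Cu(O2C-2-thienyl) (5 mol %), (R,R)-N,N-bis(1-phenylethyl)-P,P-diphenylphosphinous amide (6 mol %), Et2O, −30 °C; aq HCl; then DBU (cat.), CH2Cl2, rt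
Reagents that add atoms: none
Why: Copper-catalysed asymmetric conjugate addition of an alkenylalane (the alkenyl group transfers in preference to methyl) to the 2-substituted cyclopentenone should set C13 (3S) under ligand control, and base equilibration of the α-centre gives the more stable trans (2R) epimer.

Step 2
Reactants: 6 (2R,3S)-2-methyl-3-(prop-1-en-2-yl)cyclopentan-1-one
Product: 7 (6R,7S)-6-methyl-7-(prop-1-en-2-yl)-1,4-dioxaspiro[4.4]nonane
Conditions: ethylene glycol, PPTS (cat.), benzene, reflux, Dean–Stark
Reagents that add atoms: ethylene glycol, OCCO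
Why: Acid-catalysed ketalisation of the only ketone with azeotropic removal of water; the weak acid should not isomerise the isopropenyl group, and the trans C26 centre is the thermodynamic one.

Step 3
Reactants: 7 (6R,7S)-6-methyl-7-(prop-1-en-2-yl)-1,4-dioxaspiro[4.4]nonane
Product: 8 1-[(6R,7S)-6-methyl-1,4-dioxaspiro[4.4]nonan-7-yl]ethan-1-one
Conditions: O3, CH2Cl2/MeOH, NaHCO3, −78 °C; then Me2S, −78 °C → rt
Reagents that add atoms: ozone, [O-][O+]=O
Why: Ozonolysis with reductive work-up cleaves the only C=C to the methyl ketone; C13, now α to the acetyl group, keeps the thermodynamically preferred trans arrangement.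

Step 4
Reactants: 8 1-[(6R,7S)-6-methyl-1,4-dioxaspiro[4.4]nonan-7-yl]ethan-1-one
Product: 9 (E)-2,4,6-triisopropylbenzenesulfonyl hydrazone of 8
Conditions: 2,4,6-triisopropylbenzenesulfonohydrazide, THF, rt
Reagents that add atoms: 2,4,6-triisopropylbenzenesulfonohydrazide, NNS(=O)(=O)c1c(C(C)C)cc(C(C)C)cc1C(C)C
Why: Hydrazone formation on the unhindered methyl ketone needs no added acid, so the ketal is untouched, and gives the E isomer with the NH group syn to the methyl group.

Step 5
Reactants: 9 (E)-2,4,6-triisopropylbenzenesulfonyl hydrazone of 8; 10 cyclobutanone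
Product: 12 1-{1-[(6R,7S)-6-methyl-1,4-dioxaspiro[4.4]nonan-7-yl]ethenyl}cyclobutan-1-ol, via vinyllithium 11 (not isolated)
Conditions: n-BuLi (2.2 equiv), THF, −78 → 0 °C; then 10, −78 °C; H2O
Reagents that add atoms: none
Why: Shapiro reaction: double deprotonation (NH and the syn methyl group) followed by loss of sulfinate and N2 gives the 1-substituted vinyllithium, which adds 1,2 to the strained, electrophilic cyclobutanone; C13 is not deprotonated and no stereocentre is formed.

Step 6
Reactants: 12 1-{1-[(6R,7S)-6-methyl-1,4-dioxaspiro[4.4]nonan-7-yl]ethenyl}cyclobutan-1-ol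
Product: 13 (2S)-2-methyl-2-[(6R,7S)-6-methyl-1,4-dioxaspiro[4.4]nonan-7-yl]cyclopentan-1-one
Conditions: (R)-N-triflyl phosphoramide of 3,3′-bis(2,4,6-triisopropylphenyl)-BINOL (10 mol %), toluene, 4 Å molecular sieves, −20 °C → rt
Reagents that add atoms: none
Why: The strong chiral acid protonates the terminal alkene carbon C12, and as positive charge builds at C11 the aligned ring bond C7–C10 shifts to C11 while the hydroxyl on C7 becomes the carbonyl and returns the proton to the catalyst. The closest known reaction is the Brønsted-acid-catalysed protio-semipinacol ring expansion of 1-alkenylcyclobutanols to 2,2-disubstituted cyclopentanones, including variants with chiral acids; the N-triflyl amide is chosen because a plain phosphoric acid diester is too weak for an alkene without a donor substituent. Ring A is not closed end to end but arises by 4→5 ring expansion (1,2-alkyl shift of C10 from C7 to C11), C10–C11 being the only new skeletal bond. The one new stereocentre C11 is set by the face of C11 to which C10 migrates; the neighbouring C13 centre is expected to give only a weak bias (C14H2 on one face, C26H on the other), so the chiral counter-anion of the contact ion pair is the main control element and the matched catalyst antipode is used. The step needs face selectivity (11S, since 11R can only lead to the anti tricycle) and chemoselectivity over hydride shift, elimination and opening of the dioxolane; the release of about 20 kcal/mol of ring strain should make the shift concerted with protonation, and the dry, non-nucleophilic, cold medium should keep the ketal closed.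

Step 7
Reactants: 13 (2S)-2-methyl-2-[(6R,7S)-6-methyl-1,4-dioxaspiro[4.4]nonan-7-yl]cyclopentan-1-one
Product: 15 (5S)-5-methyl-5-[(6R,7S)-6-methyl-1,4-dioxaspiro[4.4]nonan-7-yl]cyclopent-2-en-1-one, via lithium enolate 14 (not isolated)
Conditions: LiN(iPr)2 (1.1 equiv), THF, −78 °C; then N-tert-butylbenzenesulfinimidoyl chloride, −78 °C
Reagents that add atoms: none
Why: Mukaiyama dehydrogenation: the only possible enolate (C7=C8, C11 being quaternary) reacts at sulfur and collapses by syn elimination to the C8=C9 enone at low temperature; the ring-B ketone is masked and no stereocentre is touched.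

Step 8
Reactants: 15 (5S)-5-methyl-5-[(6R,7S)-6-methyl-1,4-dioxaspiro[4.4]nonan-7-yl]cyclopent-2-en-1-one
Product: 16 (5S)-5-methyl-5-[(1S,2R)-2-methyl-3-oxocyclopentyl]cyclopent-2-en-1-one
Conditions: 1 M aq HCl, THF, rt
Reagents that add atoms: water, O
Why: Acid-catalysed hydrolysis of the dioxolane; the enone is inert, and C26, although epimerisable, already has the stable trans configuration.

Step 9
Reactants: 16 (5S)-5-methyl-5-[(1S,2R)-2-methyl-3-oxocyclopentyl]cyclopent-2-en-1-one
Product: 19 (1S,2S,4R,5S,6S)-4,6-dimethyltricyclo[4.2.1.1^{2,5}]decane-3,7-dione, via kinetic lithium enolate 17 (not isolated), via tricyclic lithium enolate 18 (not isolated)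
Conditions: LiN(iPr)2 (1.1 equiv), THF, −78 → 0 °C; then AcOH, −78 °C
Reagents that add atoms: none
Why: Kinetic deprotonation at the less substituted α-carbon C15 and intramolecular Michael addition (6-(enolexo)-exo-trig) to C9 close ring C; because C11–C13 already joins the rings, the new bond can only form cis to it on both five-membered rings, so C9 and C15 are set by the substrate and the 11S,13S pair gives the syn tricycle (any aldolate formed at C7 should revert on warming).

Step 10
Reactants: 19 (1S,2S,4R,5S,6S)-4,6-dimethyltricyclo[4.2.1.1^{2,5}]decane-3,7-dione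
Product: 20 (1S,2S,5S,6S)-4,6-dimethyltricyclo[4.2.1.1^{2,5}]deca-3,7-diene-3,7-diyl bis(trifluoromethanesulfonate)
Conditions: N-(5-chloropyridin-2-yl)-bis(trifluoromethanesulfonimide) (2.5 equiv), KN(SiMe3)2 (3 equiv, two portions), THF, −78 → 0 °C; dilute aq HCl
Reagents that add atoms: N-(5-chloropyridin-2-yl)-bis(trifluoromethanesulfonimide), FC(F)(F)S(=O)(=O)N(c1ccc(Cl)cn1)S(=O)(=O)C(F)(F)F
Why: Enol triflate formation is regiospecific because each ketone can enolise in one direction only (C11 is quaternary; a C15=C16 enolate would be a bridgehead alkene), and the triflating agent already present traps the C7 enolate before retro-Michael cleavage; the single hydrogen on C26 is endo and shielded by ring A, hence the excess base and warming for the second triflation.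

Step 11
Reactants: 21 3-methylbut-2-enal
Product: 22 (E)-3-methylbut-2-enal 4-methylbenzenesulfonyl hydrazone
Conditions: TsNHNH2, MeOH, rt
Reagents that add atoms: 4-methylbenzenesulfonohydrazide, NNS(=O)(=O)c1ccc(C)cc1
Why: Simple hydrazone formation from the aldehyde; no stereocentre is involved.

Step 12
Reactants: 22 (E)-3-methylbut-2-enal 4-methylbenzenesulfonyl hydrazone
Product: 24 3,3-dimethylcyclopropene, via 1-diazo-3-methylbut-2-ene 23 (not isolated)
Conditions: NaOMe, diglyme, 150 °C, product swept into a −78 °C trap
Reagents that add atoms: none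
Why: Aprotic Bamford–Stevens reaction: the hydrazone anion loses sulfinate to the vinyl diazoalkane, which loses N2 and closes to the cyclopropene (the established route to 3,3-dialkylcyclopropenes); the volatile product distils out as it forms.

Step 13
Reactants: 24 3,3-dimethylcyclopropene; 25 2-(2-bromoethyl)-2-methyl-1,3-dioxolane
Product: 28 (1R,3R)-1-iodo-2,2-dimethyl-3-[2-(2-methyl-1,3-dioxolan-2-yl)ethyl]cyclopropane, via Grignard reagent 26 (not isolated), via cis-cyclopropylmagnesium bromide 27 (not isolated)
Conditions: 25, Mg, THF, 25 °C; then 24, CuBr·SMe2 (5 mol %), 1-[2-(diphenylphosphino)ferrocenyl]ethyldicyclohexylphosphine (Josiphos, 6 mol %, enantiomer giving the 1R,3R iodide), Et2O/toluene, −30 → 0 °C; then I2, THF, −78 °C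
Reagents that add atoms: iodine, II
Why: Copper-catalysed enantioselective carbomagnesiation of a 3,3-disubstituted cyclopropene: syn addition across the strained C=C places the alkyl chain and magnesium cis, the chiral bisphosphine–copper catalyst chooses between the two enantiotopic faces of either alkene carbon, and iodination of the configurationally stable cyclopropylmagnesium proceeds with retention.

Step 14
Reactants: 20 (1S,2S,5S,6S)-4,6-dimethyltricyclo[4.2.1.1^{2,5}]deca-3,7-diene-3,7-diyl bis(trifluoromethanesulfonate); 28 (1R,3R)-1-iodo-2,2-dimethyl-3-[2-(2-methyl-1,3-dioxolan-2-yl)ethyl]cyclopropane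
Product: 31 bis(ethylene ketal) of the target, via cis-cyclopropyllithium 29 (not isolated), via cis-cyclopropylzinc chloride 30 (not isolated)
Conditions: 28 (3 equiv), t-BuLi (6 equiv), Et2O, −78 °C; ZnCl2 (3.3 equiv), THF, −78 °C → rt; then 20, Pd2(dba)3 (5 mol %), SPhos (20 mol %), THF/NMP, 60 °C
Reagents that add atoms: none
Why: Iodine–lithium exchange, transmetalation to zinc and Negishi coupling all proceed with retention at the cyclopropyl carbon (no β-hydride pathway), so both cis cyclopropyl groups (C6/C5 and C17/C18) arrive with the configuration of 28; the bulky electron-rich biarylphosphine is chosen for the two hindered alkenyl triflates.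

Step 15
Reactants: 31 bis(ethylene ketal) of the target
Product: 32 CNP0300925.1 (target)
Conditions: PPTS, acetone/H2O, 50 °C
Reagents that add atoms: water, O
Why: Mild acid-catalysed hydrolysis of the two side-chain dioxolanes; the weak acid should leave the vinylcyclopropanes and the diene untouched.

**Compound list**

1 | 2-methylcyclopent-2-en-1-one | CC1=CCCC1=O | starting material
2 | 2-bromopropene | CC(Br)=C | starting material
3 | isopropenyllithium | [Li]C(C)=C | intermediate
4 | dimethyl(isopropenyl)aluminium | C[Al](C)C(C)=C | intermediate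
5 | dimethylaluminium enolate of 6 (O–Al on C1, C1=C2, C3 as in 6) | C=C(C)[C@H]1CCC(O[Al](C)C)=C1C | intermediate
6 | (2R,3S)-2-methyl-3-(prop-1-en-2-yl)cyclopentan-1-one | C=C(C)[C@H]1CCC(=O)[C@@H]1C | intermediate
7 | (6R,7S)-6-methyl-7-(prop-1-en-2-yl)-1,4-dioxaspiro[4.4]nonane | C=C(C)[C@H]1CCC2(OCCO2)[C@@H]1C | intermediate
8 | 1-[(6R,7S)-6-methyl-1,4-dioxaspiro[4.4]nonan-7-yl]ethan-1-one | CC(=O)[C@H]1CCC2(OCCO2)[C@@H]1C | intermediate
9 | (E)-2,4,6-triisopropylbenzenesulfonyl hydrazone of 8 | C/C(=N\NS(=O)(=O)c1c(C(C)C)cc(C(C)C)cc1C(C)C)[C@H]2CCC3(OCCO3)[C@@H]2C | intermediate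
10 | cyclobutanone | O=C1CCC1 | starting material
11 | {1-[(6R,7S)-6-methyl-1,4-dioxaspiro[4.4]nonan-7-yl]ethenyl}lithium | [Li]C(=C)[C@H]1CCC2(OCCO2)[C@@H]1C | intermediate
12 | 1-{1-[(6R,7S)-6-methyl-1,4-dioxaspiro[4.4]nonan-7-yl]ethenyl}cyclobutan-1-ol | C=C(C1(O)CCC1)[C@H]2CCC3(OCCO3)[C@@H]2C | intermediate
13 | (2S)-2-methyl-2-[(6R,7S)-6-methyl-1,4-dioxaspiro[4.4]nonan-7-yl]cyclopentan-1-one | O=C1CCC[C@@]1(C)[C@H]2CCC3(OCCO3)[C@@H]2C | intermediate
14 | lithium enolate of 13 (C7–OLi, C7=C8) | [Li]OC1=CCC[C@@]1(C)[C@H]2CCC3(OCCO3)[C@@H]2C | intermediate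
15 | (5S)-5-methyl-5-[(6R,7S)-6-methyl-1,4-dioxaspiro[4.4]nonan-7-yl]cyclopent-2-en-1-one | O=C1C=CC[C@@]1(C)[C@H]2CCC3(OCCO3)[C@@H]2C | intermediate
16 | (5S)-5-methyl-5-[(1S,2R)-2-methyl-3-oxocyclopentyl]cyclopent-2-en-1-one | O=C1C=CC[C@@]1(C)[C@H]2CCC(=O)[C@@H]2C | intermediate
17 | kinetic lithium enolate of 16 (ring B, C16–OLi, C15=C16) | O=C1C=CC[C@@]1(C)[C@H]2CC=C(O[Li])[C@@H]2C | intermediate
18 | lithium enolate of 19 (ring A, C7–OLi, C7=C8) | [Li]OC1=C[C@@H]2C[C@@]1(C)[C@H]3C[C@@H]2C(=O)[C@@H]3C | intermediate
19 | (1S,2S,4R,5S,6S)-4,6-dimethyltricyclo[4.2.1.1^{2,5}]decane-3,7-dione (syn tricycle, C26 methyl exo) | O=C1C[C@@H]2C[C@@]1(C)[C@H]3C[C@@H]2C(=O)[C@@H]3C | intermediate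
20 | (1S,2S,5S,6S)-4,6-dimethyltricyclo[4.2.1.1^{2,5}]deca-3,7-diene-3,7-diyl bis(trifluoromethanesulfonate) | O=S(=O)(OC1=C[C@@H]2C[C@@]1(C)[C@H]3C[C@@H]2C(OS(=O)(=O)C(F)(F)F)=C3C)C(F)(F)F | intermediate
21 | 3-methylbut-2-enal | CC(C)=CC=O | starting material
22 | (E)-3-methylbut-2-enal 4-methylbenzenesulfonyl hydrazone | CC(C)=C/C=N/NS(=O)(=O)c1ccc(C)cc1 | intermediate
23 | 1-diazo-3-methylbut-2-ene | CC(C)=CC=[N+]=[N-] | intermediate
24 | 3,3-dimethylcyclopropene | CC1(C)C=C1 | intermediate
25 | 2-(2-bromoethyl)-2-methyl-1,3-dioxolane | CC1(CCBr)OCCO1 | starting material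
26 | [2-(2-methyl-1,3-dioxolan-2-yl)ethyl]magnesium bromide | CC1(CC[Mg]Br)OCCO1 | intermediate
27 | cis-{2,2-dimethyl-3-[2-(2-methyl-1,3-dioxolan-2-yl)ethyl]cyclopropyl}magnesium bromide (configuration as in 28) | CC1(OCCO1)CC[C@H]2[C@@H]([Mg]Br)C2(C)C | intermediate
28 | (1R,3R)-1-iodo-2,2-dimethyl-3-[2-(2-methyl-1,3-dioxolan-2-yl)ethyl]cyclopropane (iodine and side chain cis) | CC1(OCCO1)CC[C@H]2[C@@H](I)C2(C)C | intermediate
29 | cis-{2,2-dimethyl-3-[2-(2-methyl-1,3-dioxolan-2-yl)ethyl]cyclopropyl}lithium (configuration as in 28) | CC1(OCCO1)CC[C@H]2[C@@H]([Li])C2(C)C | intermediate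
30 | cis-{2,2-dimethyl-3-[2-(2-methyl-1,3-dioxolan-2-yl)ethyl]cyclopropyl}zinc chloride (configuration as in 28) | CC1(OCCO1)CC[C@H]2[C@@H]([Zn]Cl)C2(C)C | intermediate
31 | bis(ethylene ketal) of the target (both side-chain ketones as 2-methyl-1,3-dioxolanes) | CC1(OCCO1)CC[C@H]2[C@@H](C3=C[C@@H]4C[C@@]3(C)[C@H]5C[C@@H]4C([C@@H]6[C@H](CCC7(C)OCCO7)C6(C)C)=C5C)C2(C)C | intermediate
32 | CNP0300925.1 | CC(=O)CC[C@H]1[C@@H](C2=C[C@@H]3C[C@@]2(C)[C@H]2C[C@@H]3C([C@@H]3[C@H](CCC(C)=O)C3(C)C)=C2C)C1(C)C | target

**Step count and risks**

Total step count: 15. Longest linear sequence: 12 steps (steps 1–10, 14, 15); steps 11–13 make the cyclopropyl iodide in a side branch.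

The three steps most likely to fail:

Step 6. The 1,2-shift may occur on the wrong face of C11 (the 11R epimer, which can only give the anti tricycle), and the acid may open the dioxolane instead of protonating the alkene. The fallback sets out from 12 and replaces the proton by a bromonium ion under neutral conditions. NBS with hydroquinidine or hydroquinine 1,4-phthalazinediyl diether as catalyst (the pseudoenantiomer that leads to F1 being chosen by trial; toluene/CHCl3, −40 °C) should induce the same ring expansion anti to the bromonium ion, with catalyst-controlled face selection and an untouched ketal, giving the bromomethyl ketone F1. The C–Br bond is then reduced with Bu3SnH and AIBN in the presence of catalytic PhSeSePh, whose selenol traps the primary radical before a Dowd–Beckwith 1,2-acyl shift can occur. This returns the route at 13.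

Step 9. The conjugate addition may stall or revert because the syn tricycle is strained (ring C as a boat inside two bicyclo[3.2.1]octane units), and proton exchange could let the C26 enolate close a five-membered ring instead. The fallback sets out from 15 and makes the closure irreversible.
- Weitz–Scheffer epoxidation (H2O2, NaOH, MeOH, 0 °C) should deliver oxygen to the ring-A face opposite the ring-B substituent, giving the epoxy ketone F2.
- Ketal hydrolysis (PPTS, wet acetone) gives the epoxy diketone F3.
- LiN(iPr)2 at −78 °C forms the kinetic C15 lithium enolate F4, which opens the epoxide at C9 from the rear (6-exo-tet, driven by release of epoxide strain); AcOH quench gives the 8-exo-hydroxy diketone F5.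
- SmI2 in THF/MeOH at −78 °C removes the α-hydroxyl group and returns the route at 19.

Step 14. Transmetalation of the congested cyclopropylzinc to the two hindered alkenylpalladium centres may be too slow, so that coupling stops at one site or the triflates are cleaved; the same crowding may already slow enolisation at C26 in step 10. The fallback sets out from 19 and avoids both the triflates and the cross-coupling. The cyclopropyllithium 29 (from 28 and t-BuLi) is transmetalated with CeCl3 to the organocerium reagent F6 and added to both carbonyl groups from their open exo faces, giving the bis(tertiary alcohol) F7. Syn dehydration with methyl N-(triethylammoniosulfonyl)carbamate then removes water towards C8 and C26 (endo hydroxyl and endo hydrogen are syn; elimination into a cyclopropane or to a bridgehead is excluded by strain). This returns the route at 31.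

**Further compounds**

F1 | step 6 | (2R)-2-(bromomethyl)-2-[(6R,7S)-6-methyl-1,4-dioxaspiro[4.4]nonan-7-yl]cyclopentan-1-one | O=C1CCC[C@@]1(CBr)[C@H]2CCC3(OCCO3)[C@@H]2C
F2 | step 9 | C8–C9 epoxide of 15 (oxirane oxygen on the ring-A face opposite the ring-B substituent) | O=C1[C@@H]2O[C@@H]2C[C@@]1(C)[C@H]3CCC4(OCCO4)[C@@H]3C
F3 | step 9 | epoxy diketone (F2 with the ring-B ketone free) | O=C1[C@@H]2O[C@@H]2C[C@@]1(C)[C@H]3CCC(=O)[C@@H]3C
F4 | step 9 | kinetic lithium enolate of F3 (ring B, C15=C16) | O=C1[C@@H]2O[C@@H]2C[C@@]1(C)[C@H]3CC=C(O[Li])[C@@H]3C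
F5 | step 9 | 8-exo-hydroxy derivative of 19 | O=C1[C@H](O)[C@@H]2C[C@@]1(C)[C@H]3C[C@@H]2C(=O)[C@@H]3C
F6 | step 14 | cis-{2,2-dimethyl-3-[2-(2-methyl-1,3-dioxolan-2-yl)ethyl]cyclopropyl}cerium dichloride (configuration as in 28) | CC1(OCCO1)CC[C@H]2[C@@H]([Ce](Cl)Cl)C2(C)C
F7 | step 14 | bis(tertiary alcohol) from double exo addition to 19 (cyclopropyl groups exo, hydroxyl groups endo on C7 and C16) | CC1(OCCO1)CC[C@H]2[C@@H]([C@]3(O)C[C@@H]4C[C@@]3(C)[C@H]5C[C@@H]4[C@](O)([C@@H]6[C@H](CCC7(C)OCCO7)C6(C)C)[C@@H]5C)C2(C)C
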